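Ring C is cut at O1–C8a, C4–C4a and O1–C2. The feature used is that C8a (carrying O1) and C4a (carrying the C4 carbonyl) are neighbouring carbons of ring A, with the C5 oxygen next to C4a: this is the regiochemistry with which a 3-alkoxy aryne adds a carboxylate. In one flask, an ortho-silyl aryl triflate derived from phloroglucinol (5-O as MOM, 7-O as prenyl ether) and the ring B arylpropiolic acid should give the protected flavone by O-arylation, 1,3-acyl shift and 6-endo closure. C3 oxygenation, a [3,3] shift of the 7-O-prenyl group to C8 (giving the 1,1-dimethylallyl group) and MOM removal complete the route.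

Key step: step 10

Remark: "prenyl" means 3-methylbut-2-en-1-yl and MOM means methoxymethyl; the C8 group of the target is 2-methylbut-3-en-2-yl (1,1-dimethylallyl), the direct [3,3] product of a 7-O-prenyl ether; the target has no stereocentre; 12 and 14 are taken as purchasable.

Step 1
Reactants: 1 phloroglucinol
Product: 2 5-(methoxymethoxy)benzene-1,3-diol
Conditions: MOMCl (1.0 equiv), i-Pr2NEt, THF–DMF, 0 °C to rt
Reagents that add atoms: chloromethyl methyl ether, COCCl
Why: Williamson-type O-alkylation with the hard electrophile MOMCl should go on oxygen and not on carbon, and one equivalent should make the mono-ether the main part of a statistical mixture that is separated on silica from bis-ether and recovered 1.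

Step 2
Reactants: 2 5-(methoxymethoxy)benzene-1,3-diol; 3 prenyl bromide (1-bromo-3-methylbut-2-ene)
Product: 4 3-(methoxymethoxy)-5-(prenyloxy)phenol
Conditions: K2CO3, acetone, rt, 3 (1.0 equiv) added slowly
Reagents that add atoms: none
Why: Williamson ether synthesis, in which the potassium phenoxide in acetone is alkylated on oxygen by the primary allylic bromide (2 lacks the triketo character that drives C-alkylation of phloroglucinol), the mono-ether being separated from the symmetric bis-ether and recovered 2.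

Step 3
Reactants: 4 3-(methoxymethoxy)-5-(prenyloxy)phenol
Product: 5 3-(methoxymethoxy)-5-(prenyloxy)phenyl N-isopropylcarbamate
Conditions: i-PrNCO, Et3N (cat.), CH2Cl2, rt
Reagents that add atoms: isopropyl isocyanate, CC(C)N=C=O
Why: Amine-catalysed addition of the phenol across the isocyanate (carbamoylation) installs a group that is both the strongest ortho-director on the ring and a phenol mask removable under mild base.

Step 4
Reactants: 5 3-(methoxymethoxy)-5-(prenyloxy)phenyl N-isopropylcarbamate
Product: 9 3-(methoxymethoxy)-5-(prenyloxy)-2-(trimethylsilyl)phenyl N-isopropylcarbamate, via N-silyl carbamate 6 (not isolated), via aryllithium 7 (not isolated), via N-silyl arylsilane 8 (not isolated)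
Conditions: TBSOTf, TMEDA, Et2O, 0 °C to rt; n-BuLi, TMEDA, −78 °C; TMSCl, −78 °C to rt; aq NH4Cl–MeOH
Reagents that add atoms: chlorotrimethylsilane, C[Si](C)(C)Cl
Why: Directed ortho-metalation, in which in situ N-silylation removes the acidic N–H, n-BuLi/TMEDA should lithiate the ring carbon flanked by the two best directors (carbamate and chelating OMOM) in preference to the one beside the weakly directing prenyl ether, and TMSCl traps the aryllithium at −78 °C before an anionic Fries shift can set in.

Step 5
Reactants: 9 3-(methoxymethoxy)-5-(prenyloxy)-2-(trimethylsilyl)phenyl N-isopropylcarbamate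
Product: 11 3-(methoxymethoxy)-5-(prenyloxy)-2-(trimethylsilyl)phenyl trifluoromethanesulfonate, via 2-silylphenol 10 (not isolated)
Conditions: DBU, Et2NH, MeCN, 40 °C; then PhNTf2, rt
Reagents that add atoms: N-phenylbis(trifluoromethanesulfonimide), O=S(=O)(N(c1ccccc1)S(=O)(=O)C(F)(F)F)C(F)(F)F
Why: E1cB cleavage of the N–H carbamate releases the phenoxide and isopropyl isocyanate (scavenged by diethylamine as a urea), and O-sulfonylation by PhNTf2 in the same flask avoids isolating the acid-sensitive, electron-rich silylphenol.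

Step 6
Reactants: 12 3-bromo-4,5-dihydroxybenzaldehyde
Product: 13 3-bromo-4,5-bis(methoxymethoxy)benzaldehyde
Conditions: MOMCl (2.5 equiv), i-Pr2NEt, CH2Cl2, 0 °C to rt
Reagents that add atoms: chloromethyl methyl ether, COCCl
Why: Williamson-type double O-alkylation of the catechol under amine base, to which the aldehyde and the aryl bromide are inert.

Step 7
Reactants: 13 3-bromo-4,5-bis(methoxymethoxy)benzaldehyde; 14 prenylboronic acid pinacol ester (4,4,5,5-tetramethyl-2-(3-methylbut-2-en-1-yl)-1,3,2-dioxaborolane)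
Product: 15 3,4-bis(methoxymethoxy)-5-prenylbenzaldehyde
Conditions: PdCl2(dppf) (cat.), K3PO4, THF–H2O, 65 °C
Reagents that add atoms: none
Why: Suzuki–Miyaura allyl–aryl coupling, in which sigma–pi–sigma equilibration of the aryl(prenyl)palladium intermediate should let reductive elimination occur at the unsubstituted CH2 terminus to give the linear prenyl arene, while aldehyde and MOM ethers tolerate the phosphate base.

Step 8
Reactants: 15 3,4-bis(methoxymethoxy)-5-prenylbenzaldehyde
Product: 16 5-ethynyl-1,2-bis(methoxymethoxy)-3-prenylbenzene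
Conditions: dimethyl (1-diazo-2-oxopropyl)phosphonate, K2CO3, MeOH, 0 °C to rt
Reagents that add atoms: dimethyl (1-diazo-2-oxopropyl)phosphonate, COP(=O)(OC)C(=[N+]=[N-])C(C)=O
Why: Ohira–Bestmann variant of the Seyferth–Gilbert homologation, in which the diazomethylphosphonate anion olefinates the aldehyde and loss of N2 with 1,2-hydride shift gives the terminal alkyne under conditions harmless to MOM ethers and the prenyl group.

Step 9
Reactants: 16 5-ethynyl-1,2-bis(methoxymethoxy)-3-prenylbenzene
Product: 18 3-[3,4-bis(methoxymethoxy)-5-prenylphenyl]prop-2-ynoic acid, via lithium acetylide 17 (not isolated)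
Conditions: n-BuLi, THF, −78 °C; CO2, −78 to 0 °C; cold 1 M HCl to pH 2–3
Reagents that add atoms: carbon dioxide, O=C=O
Why: Deprotonation of the terminal alkyne and carboxylation of the lithium acetylide is the standard entry to arylpropiolic acids, and brief cold acidification should free the acid without cleaving the MOM ethers.

Step 10
Reactants: 11 3-(methoxymethoxy)-5-(prenyloxy)-2-(trimethylsilyl)phenyl trifluoromethanesulfonate; 18 3-[3,4-bis(methoxymethoxy)-5-prenylphenyl]prop-2-ynoic acid
Product: 22 5-(methoxymethoxy)-7-(prenyloxy)-2-[3,4-bis(methoxymethoxy)-5-prenylphenyl]-4H-chromen-4-one, via caesium arylpropiolate 19 (not isolated), via alkoxyaryne 20 (not isolated), via caesium 2-ynoylphenoxide 21 (not isolated)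
Conditions: 18 (1.3 equiv), Cs2CO3 (1.3 equiv), THF, rt; then CsF (3 equiv), 18-crown-6 (0.3 equiv), 65 °C, 11 added over 2 h; aq NH4Cl
Reagents that add atoms: none
Why: Proposed new method: fluoride removes the silyl group and triflate departs to give aryne 20, whose carbon distal to the OMOM-bearing carbon is attacked by the carboxylate oxygen of 19, because the inductively withdrawing alkoxy group next to the triple bond distorts the aryne and stabilises the carbanion beside it. That aryl anion, with no soluble proton donor present because the acid is delivered as its caesium salt, attacks the ester carbonyl through a four-membered alkoxide that opens to the ortho-acyl phenoxide 21, an anionic Fries-type 1,3-acyl shift forming O1–C8a and C4–C4a. Phenoxide 21 then closes ring C by 6-endo-dig oxa-Michael addition to the ynone (O1–C2), and the C3 carbanion so formed is protonated by suspended CsHCO3. The closest known reaction types are fluoride-induced aryne insertion into the C–O bond of carboxylic acids to give ortho-hydroxyaryl ketones and base-mediated cyclisation of ortho-hydroxyaryl ynones to flavones, the untested element being their union on a 3,5-dialkoxy aryne and a prenylated arylpropiolate in one flask. No stereocentre is formed. The step needs regioselective O-attack (secured by the alkoxy group adjacent to the aryne bond), acyl shift ahead of conjugate attack on the alkyne (the s-Z ester geometry keeps the alkyne carbons away from the anion), 6-endo over 5-exo closure (Michael polarisation of the ynone under aprotic basic conditions) and no ene reaction of the aryne with prenyl groups (slow addition of 11 to excess carboxylate).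

Step 11
Reactants: 22 5-(methoxymethoxy)-7-(prenyloxy)-2-[3,4-bis(methoxymethoxy)-5-prenylphenyl]-4H-chromen-4-one
Product: 25 3-hydroxy-5-(methoxymethoxy)-7-(prenyloxy)-2-[3,4-bis(methoxymethoxy)-5-prenylphenyl]-4H-chromen-4-one, via 3-lithioflavone 23 (not isolated), via lithium trimethoxyborate 24 (not isolated)
Conditions: LDA (1.5 equiv), THF, −78 °C; B(OMe)3, −78 to 0 °C; AcOH, 30% H2O2, 0 °C to rt
Reagents that add atoms: hydrogen peroxide, OO
Why: Lithiation–borylation–oxidation, in which LDA removes the C3–H of the flavone at −78 °C and the borate undergoes oxidative 1,2-migration from boron to oxygen, so the 3-hydroxyl is installed without an oxidant able to epoxidise the prenyl double bonds.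

Step 12
Reactants: 25 3-hydroxy-5-(methoxymethoxy)-7-(prenyloxy)-2-[3,4-bis(methoxymethoxy)-5-prenylphenyl]-4H-chromen-4-one
Product: 27 3,7-dihydroxy-5-(methoxymethoxy)-8-(2-methylbut-3-en-2-yl)-2-[3,4-bis(methoxymethoxy)-5-prenylphenyl]-4H-chromen-4-one, via ortho-dienone 26 (not isolated)
Conditions: Eu(fod)3 (10 mol%; fod = 6,6,7,7,8,8,8-heptafluoro-2,2-dimethyloctane-3,5-dionate), NaHCO3, PhCl, 80 °C
Reagents that add atoms: none
Why: Lanthanide-catalysed aromatic Claisen rearrangement ([3,3] shift with allylic inversion through dienone 26), which with the C5 oxygen capped and not chelated to C4=O should deliver the 1,1-dimethylallyl group to C8, the end of the C7–C8 bond of higher double-bond character in a chromone, and not to C6.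

Step 13
Reactants: 27 3,7-dihydroxy-5-(methoxymethoxy)-8-(2-methylbut-3-en-2-yl)-2-[3,4-bis(methoxymethoxy)-5-prenylphenyl]-4H-chromen-4-one
Product: 28 3,5,7-trihydroxy-2-[3,4-dihydroxy-5-(3-methylbut-2-en-1-yl)phenyl]-8-(2-methylbut-3-en-2-yl)-4H-chromen-4-one
Conditions: HCl (1 M in MeOH), 25–40 °C
Reagents that add atoms: none
Why: Acid-catalysed acetal exchange (MOM ether methanolysis) removes the three MOM groups as dimethoxymethane, and dilute methanolic HCl near room temperature should leave the prenyl and 1,1-dimethylallyl groups uncyclised beside their phenols.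

Compound list
1 | phloroglucinol | Oc1cc(O)cc(O)c1 | starting material
2 | 5-(methoxymethoxy)benzene-1,3-diol | COCOc1cc(O)cc(O)c1 | intermediate
3 | prenyl bromide (1-bromo-3-methylbut-2-ene) | CC(C)=CCBr | starting material
4 | 3-(methoxymethoxy)-5-(prenyloxy)phenol | COCOc1cc(O)cc(OCC=C(C)C)c1 | intermediate
5 | 3-(methoxymethoxy)-5-(prenyloxy)phenyl N-isopropylcarbamate | CC(C)NC(=O)Oc1cc(OCOC)cc(OCC=C(C)C)c1 | intermediate
6 | N-(tert-butyldimethylsilyl) derivative of 5 (in situ) | CC(C)N(C(=O)Oc1cc(OCOC)cc(OCC=C(C)C)c1)[Si](C)(C)C(C)(C)C | intermediate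
7 | 2-lithio derivative of 6, lithium between the carbamate and OMOM carbons (in situ) | [Li]c1c(OCOC)cc(OCC=C(C)C)cc1OC(=O)N(C(C)C)[Si](C)(C)C(C)(C)C | intermediate
8 | 2-(trimethylsilyl) derivative of 6 (in situ) | C[Si](C)(C)c1c(OCOC)cc(OCC=C(C)C)cc1OC(=O)N(C(C)C)[Si](C)(C)C(C)(C)C | intermediate
9 | 3-(methoxymethoxy)-5-(prenyloxy)-2-(trimethylsilyl)phenyl N-isopropylcarbamate | C[Si](C)(C)c1c(OCOC)cc(OCC=C(C)C)cc1OC(=O)NC(C)C | intermediate
10 | 3-(methoxymethoxy)-5-(prenyloxy)-2-(trimethylsilyl)phenol (in situ, as its DBU-H+ phenoxide) | C[Si](C)(C)c1c(OCOC)cc(OCC=C(C)C)cc1O | intermediate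
11 | 3-(methoxymethoxy)-5-(prenyloxy)-2-(trimethylsilyl)phenyl trifluoromethanesulfonate | C[Si](C)(C)c1c(OCOC)cc(OCC=C(C)C)cc1OS(=O)(=O)C(F)(F)F | intermediate
12 | 3-bromo-4,5-dihydroxybenzaldehyde | O=Cc1cc(O)c(O)c(Br)c1 | starting material
13 | 3-bromo-4,5-bis(methoxymethoxy)benzaldehyde | O=Cc1cc(OCOC)c(OCOC)c(Br)c1 | intermediate
14 | prenylboronic acid pinacol ester | CC(C)=CCB1OC(C)(C)C(C)(C)O1 | starting material
15 | 3,4-bis(methoxymethoxy)-5-prenylbenzaldehyde | O=Cc1cc(OCOC)c(OCOC)c(CC=C(C)C)c1 | intermediate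
16 | 5-ethynyl-1,2-bis(methoxymethoxy)-3-prenylbenzene | C#Cc1cc(OCOC)c(OCOC)c(CC=C(C)C)c1 | intermediate
17 | lithium acetylide of 16 (in situ) | [Li]C#Cc1cc(OCOC)c(OCOC)c(CC=C(C)C)c1 | intermediate
18 | 3-[3,4-bis(methoxymethoxy)-5-prenylphenyl]prop-2-ynoic acid | OC(=O)C#Cc1cc(OCOC)c(OCOC)c(CC=C(C)C)c1 | intermediate
19 | caesium 3-[3,4-bis(methoxymethoxy)-5-prenylphenyl]prop-2-ynoate (in situ) | [Cs+].[O-]C(=O)C#Cc1cc(OCOC)c(OCOC)c(CC=C(C)C)c1 | intermediate
20 | 1,2-didehydro-3-(methoxymethoxy)-5-(prenyloxy)benzene (aryne, in situ) | COCOC1=CC(OCC=C(C)C)=CC#C1 | intermediate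
21 | caesium 2-{3-[3,4-bis(methoxymethoxy)-5-prenylphenyl]prop-2-ynoyl}-3-(methoxymethoxy)-5-(prenyloxy)phenoxide (in situ) | [Cs+].[O-]c1cc(OCC=C(C)C)cc(OCOC)c1C(=O)C#Cc1cc(OCOC)c(OCOC)c(CC=C(C)C)c1 | intermediate
22 | 5-(methoxymethoxy)-7-(prenyloxy)-2-[3,4-bis(methoxymethoxy)-5-prenylphenyl]-4H-chromen-4-one | CC(C)=CCOc1cc(OCOC)c2c(=O)cc(-c3cc(OCOC)c(OCOC)c(CC=C(C)C)c3)oc2c1 | intermediate
23 | 3-lithio derivative of 22 (in situ) | CC(C)=CCOc1cc(OCOC)c2c(=O)c([Li])c(-c3cc(OCOC)c(OCOC)c(CC=C(C)C)c3)oc2c1 | intermediate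
24 | lithium trimethoxyborate of 22, boron on C3 (in situ) | CC(C)=CCOc1cc(OCOC)c2c(=O)c([B-](OC)(OC)OC)c(-c3cc(OCOC)c(OCOC)c(CC=C(C)C)c3)oc2c1.[Li+] | intermediate
25 | 3-hydroxy-5-(methoxymethoxy)-7-(prenyloxy)-2-[3,4-bis(methoxymethoxy)-5-prenylphenyl]-4H-chromen-4-one | CC(C)=CCOc1cc(OCOC)c2c(=O)c(O)c(-c3cc(OCOC)c(OCOC)c(CC=C(C)C)c3)oc2c1 | intermediate
26 | ortho-dienone: 3-hydroxy-5-(methoxymethoxy)-8-(2-methylbut-3-en-2-yl)-2-[3,4-bis(methoxymethoxy)-5-prenylphenyl]-8H-chromene-4,7-dione (racemic at C8, in situ) | C=CC(C)(C)C1C(=O)C=C(OCOC)C2=C1OC(c3cc(OCOC)c(OCOC)c(CC=C(C)C)c3)=C(O)C2=O | intermediate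
27 | 3,7-dihydroxy-5-(methoxymethoxy)-8-(2-methylbut-3-en-2-yl)-2-[3,4-bis(methoxymethoxy)-5-prenylphenyl]-4H-chromen-4-one | C=CC(C)(C)c1c(O)cc(OCOC)c2c(=O)c(O)c(-c3cc(OCOC)c(OCOC)c(CC=C(C)C)c3)oc12 | intermediate
28 | 3,5,7-trihydroxy-2-[3,4-dihydroxy-5-(3-methylbut-2-en-1-yl)phenyl]-8-(2-methylbut-3-en-2-yl)-4H-chromen-4-one | C=CC(C)(C)c1c(O)cc(O)c2c(=O)c(O)c(-c3cc(O)c(O)c(CC=C(C)C)c3)oc12 | target

Total step count: 13. Longest linear sequence: 9 steps (steps 1–5 and 10–13); the ring B branch (steps 6–9) joins at step 10.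

Steps most likely to fail

Step 10. The aryl anion formed after O-arylation may be protonated or may add to the alkyne before the acyl group has shifted. The aryne may also be consumed by ene reaction with a prenyl group, or the ynone phenoxide may close 5-exo. Each of these diverts material from the flavone. The fallback uses known chemistry, sets out from carbamate 5 and acid 18, and returns at flavone 22. Acid 18 is coupled with N,O-dimethylhydroxylamine hydrochloride (EDC·HCl, i-Pr2NEt, CH2Cl2) to give the Weinreb amide N-methoxy-N-methyl-3-[3,4-bis(methoxymethoxy)-5-prenylphenyl]prop-2-ynamide F1. Aryllithium 7, generated from 5 exactly as in step 4, is quenched at −78 °C with F1 in place of TMSCl (directed ortho-metalation followed by acylation). This gives the N-silylated ynone 2-{3-[3,4-bis(methoxymethoxy)-5-prenylphenyl]prop-2-ynoyl}-3-(methoxymethoxy)-5-(prenyloxy)phenyl N-(tert-butyldimethylsilyl)-N-isopropylcarbamate F2, whose N–Si bond is hydrolysed on work-up to 2-{3-[3,4-bis(methoxymethoxy)-5-prenylphenyl]prop-2-ynoyl}-3-(methoxymethoxy)-5-(prenyloxy)phenyl N-isopropylcarbamate F3. DBU and Et2NH in MeCN at 40 °C then free the phenoxide by E1cB cleavage, and amine-mediated 6-endo cyclisation of the ortho-hydroxyaryl ynone gives 22.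

Step 12. The 3-hydroxy-4-keto unit may bind the trivalent europium centre so firmly that turnover stalls. The higher temperature then needed invites loss of MOM groups and further migration of the allyl unit (towards C6 or by abnormal Claisen pathways). The fallback sets out from 25 and returns at target 28, running the shift on a fully etherified flavonol, where only ether and carbonyl oxygens compete for the metal. The 3-hydroxyl is capped (MOMCl, i-Pr2NEt, CH2Cl2) to give 3,5-bis(methoxymethoxy)-7-(prenyloxy)-2-[3,4-bis(methoxymethoxy)-5-prenylphenyl]-4H-chromen-4-one F4. Eu(fod)3 in PhCl at 80 °C should then give 7-hydroxy-3,5-bis(methoxymethoxy)-8-(2-methylbut-3-en-2-yl)-2-[3,4-bis(methoxymethoxy)-5-prenylphenyl]-4H-chromen-4-one F5. Methanolic HCl removes all four MOM groups to give 28.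

Step 4. Lithiation may compete at the ring carbon between the carbamate and the prenyl ether, or the allylic OCH2 may be deprotonated and rearrange (Wittig shift). Either gives isomeric or degraded silanes. The fallback sets out from diol 2 and returns at 9, introducing the prenyl group only after the silicon is in place. Diol 2 is mono-carbamoylated (i-PrNCO, 1 equiv, Et3N cat.) to 3-hydroxy-5-(methoxymethoxy)phenyl N-isopropylcarbamate F6. The step 4 protocol with 2.2 equiv TBSOTf also caps the free phenol, and the bulky, non-directing silyl ether leaves only the carbon between carbamate and OMOM open to n-BuLi. TMSCl quench and work-up should therefore give 5-[(tert-butyldimethylsilyl)oxy]-3-(methoxymethoxy)-2-(trimethylsilyl)phenyl N-isopropylcarbamate F7. Buffered TBAF (AcOH, THF, 0 °C) cleaves only the aryl silyl ether to 5-hydroxy-3-(methoxymethoxy)-2-(trimethylsilyl)phenyl N-isopropylcarbamate F8. Mitsunobu etherification with 3-methylbut-2-en-1-ol (PPh3, DIAD, THF) then gives 9.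

Further compounds
F1 | step 10 | N-methoxy-N-methyl-3-[3,4-bis(methoxymethoxy)-5-prenylphenyl]prop-2-ynamide | CON(C)C(=O)C#Cc1cc(OCOC)c(OCOC)c(CC=C(C)C)c1
F2 | step 10 | 2-{3-[3,4-bis(methoxymethoxy)-5-prenylphenyl]prop-2-ynoyl}-3-(methoxymethoxy)-5-(prenyloxy)phenyl N-(tert-butyldimethylsilyl)-N-isopropylcarbamate | CC(C)N(C(=O)Oc1cc(OCC=C(C)C)cc(OCOC)c1C(=O)C#Cc1cc(OCOC)c(OCOC)c(CC=C(C)C)c1)[Si](C)(C)C(C)(C)C
F3 | step 10 | 2-{3-[3,4-bis(methoxymethoxy)-5-prenylphenyl]prop-2-ynoyl}-3-(methoxymethoxy)-5-(prenyloxy)phenyl N-isopropylcarbamate | CC(C)NC(=O)Oc1cc(OCC=C(C)C)cc(OCOC)c1C(=O)C#Cc1cc(OCOC)c(OCOC)c(CC=C(C)C)c1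
F4 | step 12 | 3,5-bis(methoxymethoxy)-7-(prenyloxy)-2-[3,4-bis(methoxymethoxy)-5-prenylphenyl]-4H-chromen-4-one | CC(C)=CCOc1cc(OCOC)c2c(=O)c(OCOC)c(-c3cc(OCOC)c(OCOC)c(CC=C(C)C)c3)oc2c1
F5 | step 12 | 7-hydroxy-3,5-bis(methoxymethoxy)-8-(2-methylbut-3-en-2-yl)-2-[3,4-bis(methoxymethoxy)-5-prenylphenyl]-4H-chromen-4-one | C=CC(C)(C)c1c(O)cc(OCOC)c2c(=O)c(OCOC)c(-c3cc(OCOC)c(OCOC)c(CC=C(C)C)c3)oc12
F6 | step 4 | 3-hydroxy-5-(methoxymethoxy)phenyl N-isopropylcarbamate | CC(C)NC(=O)Oc1cc(O)cc(OCOC)c1
F7 | step 4 | 5-[(tert-butyldimethylsilyl)oxy]-3-(methoxymethoxy)-2-(trimethylsilyl)phenyl N-isopropylcarbamate | C[Si](C)(C)c1c(OCOC)cc(O[Si](C)(C)C(C)(C)C)cc1OC(=O)NC(C)C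
F8 | step 4 | 5-hydroxy-3-(methoxymethoxy)-2-(trimethylsilyl)phenyl N-isopropylcarbamate | C[Si](C)(C)c1c(OCOC)cc(O)cc1OC(=O)NC(C)C
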